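## Retrosynthetic overview

1. Target 20 ⇐ pentabenzyl ether 19 by hydrogenolysis of five O–benzyl bonds in the last step.
2. 19 ⇐ (E)-3-aryloxyacrylic acid 17 by breaking C4–C4a. An intramolecular Friedel–Crafts acylation closes ring C, the only ring formed in the route; rings A and B are bought as arenes.
3. Feature used: C4a of ring A is the single free carbon ortho to the ring C oxygen O1, because the other ortho carbon, C8, bears oxygen. C4a lies ortho to the C5 oxygen and para to the C7 methoxy, so an acyl carbon (C4) tethered through O1–C2=C3 can attack only there.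
4. 17 ⇐ phenol 6 + enol triflate 15 (O1–C2 bond, vinylic substitution), then ester hydrolysis. 15 ⇐ β-keto ester 13 ⇐ aroyl chloride 10 + methyl benzyloxyacetate 11 (C2–C3 bond, crossed Claisen).
5. 6 ⇐ o-vanillin 1 (Elbs hydroxylation, benzylation, Baeyer–Villiger). 10 ⇐ 3,5-dihydroxy-4-methoxybenzoic acid 7.

Key step: step 11

Remark: the target has no stereocentre. In alkenes 15–18 the descriptor (E) means that the carboxyl carbon is cis to the oxygen substituent on the neighbouring alkene carbon, which is the geometry the ring closure needs.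

## Route

Step 1
Reactants: 1 o-vanillin
Product: 3 2,5-dihydroxy-3-methoxybenzaldehyde, via potassium aryl sulfate 2 (not isolated)
Conditions: K2S2O8, aq KOH, 0–20 °C; then conc. HCl, 90 °C
Reagents that add atoms: potassium peroxodisulfate, [K+].[K+].[O-]S(=O)(=O)OOS(=O)(=O)[O-]
Why: Elbs persulfate oxidation, in which the phenoxide attacks a peroxide oxygen through its free para carbon (C5) and the aryl sulfate is then hydrolysed by hot acid.

Step 2
Reactants: 3 2,5-dihydroxy-3-methoxybenzaldehyde
Product: 4 2,5-bis(benzyloxy)-3-methoxybenzaldehyde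
Conditions: BnBr, K2CO3, DMF, 60 °C, N2
Reagents that add atoms: benzyl bromide, BrCc1ccccc1
Why: Williamson ether synthesis on both phenoxides, run under nitrogen because the hydroquinone is air-sensitive in base.

Step 3
Reactants: 4 2,5-bis(benzyloxy)-3-methoxybenzaldehyde
Product: 6 2,5-bis(benzyloxy)-3-methoxyphenol, via aryl formate 5 (not isolated)
Conditions: mCPBA, CH2Cl2, 0 °C to rt; aq Na2S2O3/NaHCO3 wash; then K2CO3 (cat.), MeOH, rt
Reagents that add atoms: 3-chloroperoxybenzoic acid, OOC(=O)c1cccc(Cl)c1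
Why: Baeyer–Villiger (Dakin-type) oxidation, in which the electron-rich, ortho-alkoxylated aryl group migrates in the Criegee adduct and the resulting formate is methanolysed under mild base that leaves the benzyl ethers intact.

Step 4
Reactants: 7 3,5-dihydroxy-4-methoxybenzoic acid
Product: 8 benzyl 3,5-bis(benzyloxy)-4-methoxybenzoate
Conditions: BnBr, K2CO3, DMF, 70 °C
Reagents that add atoms: benzyl bromide, BrCc1ccccc1
Why: Williamson ether synthesis on both phenols together with alkylation of the carboxylate.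

Step 5
Reactants: 8 benzyl 3,5-bis(benzyloxy)-4-methoxybenzoate
Product: 9 3,5-bis(benzyloxy)-4-methoxybenzoic acid
Conditions: KOH, THF/MeOH/H2O, 60 °C; then 1 M HCl
Reagents that add atoms: potassium hydroxide, [K+].[OH-]
Why: Saponification cleaves only the benzyl ester, since aryl benzyl ethers are inert to hydroxide.

Step 6
Reactants: 9 3,5-bis(benzyloxy)-4-methoxybenzoic acid
Product: 10 3,5-bis(benzyloxy)-4-methoxybenzoyl chloride
Conditions: (COCl)2, DMF (cat.), CH2Cl2, 0 °C to rt; evaporation
Reagents that add atoms: oxalyl chloride, ClC(=O)C(=O)Cl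
Why: Acid chloride formation through the Vilsmeier-type chloroiminium catalyst is mild enough for the benzyl ethers.

Step 7
Reactants: 10 3,5-bis(benzyloxy)-4-methoxybenzoyl chloride; 11 methyl benzyloxyacetate
Product: 13 methyl 2-(benzyloxy)-3-[3,5-bis(benzyloxy)-4-methoxyphenyl]-3-oxopropanoate (racemic), via chelated lithium enolate 12 (not isolated)
Conditions: 11 (2.2 equiv), LDA (2.2 equiv), THF, −78 °C; then 10 (1 equiv), −78 to −40 °C; aq NH4Cl
Reagents that add atoms: none
Why: Crossed Claisen condensation, in which the glycolate enolate is C-acylated by the non-enolisable aroyl chloride and the second equivalent of enolate takes up the acidic proton of the β-keto ester.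

Step 8
Reactants: 13 methyl 2-(benzyloxy)-3-[3,5-bis(benzyloxy)-4-methoxyphenyl]-3-oxopropanoate
Product: 15 methyl (E)-2-(benzyloxy)-3-[3,5-bis(benzyloxy)-4-methoxyphenyl]-3-{[(trifluoromethyl)sulfonyl]oxy}acrylate, via sodium enolate 14 (not isolated)
Conditions: NaH, Et2O, 0 °C; then Tf2O, 0 °C
Reagents that add atoms: trifluoromethanesulfonic anhydride, O=S(=O)(OS(=O)(=O)C(F)(F)F)C(F)(F)F
Why: O-sulfonylation of the chelated sodium enolate (enol triflate formation) should place the triflate cis to the ester and remove the only stereocentre of 13.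

Step 9
Reactants: 6 2,5-bis(benzyloxy)-3-methoxyphenol; 15 methyl (E)-2-(benzyloxy)-3-[3,5-bis(benzyloxy)-4-methoxyphenyl]-3-{[(trifluoromethyl)sulfonyl]oxy}acrylate
Product: 16 methyl (E)-2-(benzyloxy)-3-[2,5-bis(benzyloxy)-3-methoxyphenoxy]-3-[3,5-bis(benzyloxy)-4-methoxyphenyl]acrylate
Conditions: Cs2CO3, DMF, rt to 50 °C; any (Z)-isomer removed by chromatography
Reagents that add atoms: none
Why: Nucleophilic vinylic substitution (addition–elimination), in which the phenoxide adds to the β-carbon activated by the ester and triflate is expelled from the short-lived ester-stabilised carbanion, largely with retention of geometry.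

Step 10
Reactants: 16 methyl (E)-2-(benzyloxy)-3-[2,5-bis(benzyloxy)-3-methoxyphenoxy]-3-[3,5-bis(benzyloxy)-4-methoxyphenyl]acrylate
Product: 17 (E)-2-(benzyloxy)-3-[2,5-bis(benzyloxy)-3-methoxyphenoxy]-3-[3,5-bis(benzyloxy)-4-methoxyphenyl]acrylic acid
Conditions: LiOH·H2O, THF/MeOH/H2O, 40 °C; then 1 M HCl to pH 3, 0 °C
Reagents that add atoms: lithium hydroxide, [Li+].[OH-]
Why: Saponification of the methyl ester, which the aryl vinyl ether and the benzyl ethers should tolerate, as in the classical hydrolysis of β-aryloxycinnamates.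

Step 11
Reactants: 17 (E)-2-(benzyloxy)-3-[2,5-bis(benzyloxy)-3-methoxyphenoxy]-3-[3,5-bis(benzyloxy)-4-methoxyphenyl]acrylic acid
Product: 19 3,5,8-tris(benzyloxy)-2-[3,5-bis(benzyloxy)-4-methoxyphenyl]-7-methoxy-4H-chromen-4-one, via mixed trifluoroacetic anhydride 18 (not isolated)
Conditions: TFAA (3 equiv), CH2Cl2 (0.02 M), 0 °C to rt
Reagents that add atoms: none
Why: TFAA converts acid 17 into mixed anhydride 18, whose acyl carbon (the future C4), directly or after TFA-assisted ionisation to an acylium ion stabilised by the two enol-ether oxygens, is attacked by C4a of ring A, and loss of the proton from the Wheland intermediate gives the 4-pyranone. The closest known reaction type is the intramolecular Friedel–Crafts acylation of 3-aryloxyacrylic (β-aryloxycinnamic) acids to chromones and flavones. Ring C closes as a six-membered ring by electrophilic aromatic substitution (6-exo-trig at the anhydride carbonyl), forming C4–C4a, and no stereocentre is created. Regioselectivity on ring A is secured by the substrate, because the tether through O1 reaches only the two ortho carbons, C8 carries a benzyloxy group, and the free one (C4a) is activated by the ortho C5 oxygen and the para C7 methoxy. Chemoselectivity against acylation of the electron-rich ring B, which would give an indenone, rests on the (E) geometry that holds the acyl carbon cis to the aryloxy oxygen and trans to ring B, and on the easier six-membered closure should the double bond isomerise. The benzyl ethers should survive because the reaction runs at or below room temperature, dilute, and without a metal Lewis acid.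

Step 12
Reactants: 19 3,5,8-tris(benzyloxy)-2-[3,5-bis(benzyloxy)-4-methoxyphenyl]-7-methoxy-4H-chromen-4-one
Product: 20 3,5,8-trihydroxy-2-(3,5-dihydroxy-4-methoxyphenyl)-7-methoxy-4H-chromen-4-one
Conditions: H2 (1 atm), Pd/C (10 wt%), THF/MeOH, rt; degassed solvents, filtration under argon
Reagents that add atoms: none
Why: Catalytic hydrogenolysis cleaves all five benzyl ethers, the two methyl ethers and the flavonol C2=C3 bond are not reduced under these conditions, and air is excluded because the 5,8-dihydroxy ring A is a hydroquinone.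

## Compound list

1 | o-vanillin (2-hydroxy-3-methoxybenzaldehyde) | COc1cccc(C=O)c1O | starting material
2 | potassium 3-formyl-4-hydroxy-5-methoxyphenyl sulfate | COc1cc(OS(=O)(=O)[O-])cc(C=O)c1O.[K+] | intermediate
3 | 2,5-dihydroxy-3-methoxybenzaldehyde | COc1cc(O)cc(C=O)c1O | intermediate
4 | 2,5-bis(benzyloxy)-3-methoxybenzaldehyde | COc1cc(OCc2ccccc2)cc(C=O)c1OCc1ccccc1 | intermediate
5 | 2,5-bis(benzyloxy)-3-methoxyphenyl formate | COc1cc(OCc2ccccc2)cc(OC=O)c1OCc1ccccc1 | intermediate
6 | 2,5-bis(benzyloxy)-3-methoxyphenol | COc1cc(OCc2ccccc2)cc(O)c1OCc1ccccc1 | intermediate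
7 | 3,5-dihydroxy-4-methoxybenzoic acid | COc1c(O)cc(C(=O)O)cc1O | starting material
8 | benzyl 3,5-bis(benzyloxy)-4-methoxybenzoate | COc1c(OCc2ccccc2)cc(C(=O)OCc2ccccc2)cc1OCc1ccccc1 | intermediate
9 | 3,5-bis(benzyloxy)-4-methoxybenzoic acid | COc1c(OCc2ccccc2)cc(C(=O)O)cc1OCc1ccccc1 | intermediate
10 | 3,5-bis(benzyloxy)-4-methoxybenzoyl chloride | COc1c(OCc2ccccc2)cc(C(=O)Cl)cc1OCc1ccccc1 | intermediate
11 | methyl benzyloxyacetate | COC(=O)COCc1ccccc1 | starting material
12 | lithium 2-(benzyloxy)-1-methoxyethen-1-olate (chelated enolate of 11, O–Li cis to the benzyloxy group) | [Li+].[O-]/C(OC)=C\OCc1ccccc1 | intermediate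
13 | methyl 2-(benzyloxy)-3-[3,5-bis(benzyloxy)-4-methoxyphenyl]-3-oxopropanoate (racemic) | COC(=O)C(OCc1ccccc1)C(=O)c1cc(OCc2ccccc2)c(OC)c(OCc2ccccc2)c1 | intermediate
14 | sodium enolate of 13 (chelated, O–Na cis to the ester) | COC(=O)/C(OCc1ccccc1)=C(\[O-])c1cc(OCc2ccccc2)c(OC)c(OCc2ccccc2)c1.[Na+] | intermediate
15 | methyl (E)-2-(benzyloxy)-3-[3,5-bis(benzyloxy)-4-methoxyphenyl]-3-{[(trifluoromethyl)sulfonyl]oxy}acrylate | COC(=O)/C(OCc1ccccc1)=C(\OS(=O)(=O)C(F)(F)F)c1cc(OCc2ccccc2)c(OC)c(OCc2ccccc2)c1 | intermediate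
16 | methyl (E)-2-(benzyloxy)-3-[2,5-bis(benzyloxy)-3-methoxyphenoxy]-3-[3,5-bis(benzyloxy)-4-methoxyphenyl]acrylate | COC(=O)/C(OCc1ccccc1)=C(\Oc1cc(OCc2ccccc2)cc(OC)c1OCc1ccccc1)c1cc(OCc2ccccc2)c(OC)c(OCc2ccccc2)c1 | intermediate
17 | (E)-2-(benzyloxy)-3-[2,5-bis(benzyloxy)-3-methoxyphenoxy]-3-[3,5-bis(benzyloxy)-4-methoxyphenyl]acrylic acid | OC(=O)/C(OCc1ccccc1)=C(\Oc1cc(OCc2ccccc2)cc(OC)c1OCc1ccccc1)c1cc(OCc2ccccc2)c(OC)c(OCc2ccccc2)c1 | intermediate
18 | mixed anhydride of 17 with trifluoroacetic acid, (E) | O=C(OC(=O)C(F)(F)F)/C(OCc1ccccc1)=C(\Oc1cc(OCc2ccccc2)cc(OC)c1OCc1ccccc1)c1cc(OCc2ccccc2)c(OC)c(OCc2ccccc2)c1 | intermediate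
19 | 3,5,8-tris(benzyloxy)-2-[3,5-bis(benzyloxy)-4-methoxyphenyl]-7-methoxy-4H-chromen-4-one | COc1cc(OCc2ccccc2)c2c(=O)c(OCc3ccccc3)c(-c3cc(OCc4ccccc4)c(OC)c(OCc4ccccc4)c3)oc2c1OCc1ccccc1 | intermediate
20 | 3,5,8-trihydroxy-2-(3,5-dihydroxy-4-methoxyphenyl)-7-methoxy-4H-chromen-4-one | COc1cc(O)c2c(=O)c(O)c(-c3cc(O)c(OC)c(O)c3)oc2c1O | target

## Step count and risks

Total step count: 12. Longest linear sequence: 9 steps (7 → 20, steps 4–12). The o-vanillin branch adds 3 steps before the fragments meet in step 9.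

Steps most likely to fail:

1. Step 11 (ring closure). Acid may cleave or shift benzyl groups onto the electron-rich rings. The activated acid may isomerise about C2=C3 and then acylate ring B. The donor-stabilised acyl species may also ionise too slowly. The fallback sets out from phenol 6 and β-keto ester 13 and comes back at 19. It is a thermal Mentzer-type condensation: 6 and 13 are heated in diphenyl ether at about 220–240 °C under nitrogen with distillation of methanol. The β-keto ester should acylate the only free ortho carbon of the phenol (the future C4a) with loss of methanol, giving 1-[3,6-bis(benzyloxy)-2-hydroxy-4-methoxyphenyl]-2-(benzyloxy)-3-[3,5-bis(benzyloxy)-4-methoxyphenyl]propane-1,3-dione F1. Its phenol oxygen then condenses with the ring B ketone and water is lost, giving 19. This makes C4–C4a intermolecularly under neutral conditions and O1–C2 last, so it needs neither acid nor a defined alkene geometry.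

2. Step 9 (aryl vinyl ether). The phenoxide may attack sulfur instead of carbon, transferring the triflyl group and returning the enolate of 13. Addition to the tetrasubstituted, donor-substituted β-carbon may be too slow. The geometry may scramble in the carbanion intermediate. The fallback sets out from acid chloride 10 and phenol 6 and comes back at 20. It leaves the C3 oxygen out of the acrylate and installs it after ring closure.
   - Acylation of the lithium enolate of methyl acetate with 10 (LDA, THF, −78 °C) should give methyl 3-[3,5-bis(benzyloxy)-4-methoxyphenyl]-3-oxopropanoate F2.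
   - Tf2O, LiOTf and Et3N in CH2Cl2 should give methyl (Z)-3-[3,5-bis(benzyloxy)-4-methoxyphenyl]-3-{[(trifluoromethyl)sulfonyl]oxy}acrylate F3.
   - The β-carbon of F3 is less hindered and carries no α-donor, so with 6 and Cs2CO3 in DMF it should give methyl (Z)-3-[2,5-bis(benzyloxy)-3-methoxyphenoxy]-3-[3,5-bis(benzyloxy)-4-methoxyphenyl]acrylate F4, a β-aryloxycinnamate of the classical substrate class.
   - LiOH should give (Z)-3-[2,5-bis(benzyloxy)-3-methoxyphenoxy]-3-[3,5-bis(benzyloxy)-4-methoxyphenyl]acrylic acid F5.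
   - TFAA should close ring C as in step 11, through the mixed trifluoroacetic anhydride of F5 F6, to 5,8-bis(benzyloxy)-2-[3,5-bis(benzyloxy)-4-methoxyphenyl]-7-methoxy-4H-chromen-4-one F7.
   - Dimethyldioxirane (acetone/CH2Cl2, 0 °C) should epoxidise C2=C3 to the racemic cis-fused 2,3-epoxide 3,6-bis(benzyloxy)-1a-[3,5-bis(benzyloxy)-4-methoxyphenyl]-4-methoxy-1a,7a-dihydro-7H-oxireno[2,3-b]chromen-7-one F8.
   - Catalytic TsOH should isomerise F8 to 5,8-bis(benzyloxy)-2-[3,5-bis(benzyloxy)-4-methoxyphenyl]-3-hydroxy-7-methoxy-4H-chromen-4-one F9.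
   - Hydrogenolysis (H2, Pd/C) of the four benzyl ethers of F9 gives 20.

3. Step 7 (crossed Claisen). The glycolate enolate may self-condense, the product enolate may be O-acylated or acylated twice, and proton transfer may stop conversion early. The fallback sets out from acid chloride 10 and comes back at 13. Acylation of methyl diazoacetate with 10 (Et3N, MeCN, 0 °C to rt) should give methyl 2-diazo-3-[3,5-bis(benzyloxy)-4-methoxyphenyl]-3-oxopropanoate F10. O–H insertion of the rhodium carbenoid derived from F10 into benzyl alcohol, catalysed by dirhodium tetraacetate Rh2(OAc)4 (CH2Cl2, rt), then gives 13.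

## Further compounds

F1 | step 11 | 1-[3,6-bis(benzyloxy)-2-hydroxy-4-methoxyphenyl]-2-(benzyloxy)-3-[3,5-bis(benzyloxy)-4-methoxyphenyl]propane-1,3-dione (racemic) | COc1cc(OCc2ccccc2)c(C(=O)C(OCc2ccccc2)C(=O)c2cc(OCc3ccccc3)c(OC)c(OCc3ccccc3)c2)c(O)c1OCc1ccccc1
F2 | step 9 | methyl 3-[3,5-bis(benzyloxy)-4-methoxyphenyl]-3-oxopropanoate | COC(=O)CC(=O)c1cc(OCc2ccccc2)c(OC)c(OCc2ccccc2)c1
F3 | step 9 | methyl (Z)-3-[3,5-bis(benzyloxy)-4-methoxyphenyl]-3-{[(trifluoromethyl)sulfonyl]oxy}acrylate | COC(=O)/C=C(\OS(=O)(=O)C(F)(F)F)c1cc(OCc2ccccc2)c(OC)c(OCc2ccccc2)c1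
F4 | step 9 | methyl (Z)-3-[2,5-bis(benzyloxy)-3-methoxyphenoxy]-3-[3,5-bis(benzyloxy)-4-methoxyphenyl]acrylate | COC(=O)/C=C(\Oc1cc(OCc2ccccc2)cc(OC)c1OCc1ccccc1)c1cc(OCc2ccccc2)c(OC)c(OCc2ccccc2)c1
F5 | step 9 | (Z)-3-[2,5-bis(benzyloxy)-3-methoxyphenoxy]-3-[3,5-bis(benzyloxy)-4-methoxyphenyl]acrylic acid | OC(=O)/C=C(\Oc1cc(OCc2ccccc2)cc(OC)c1OCc1ccccc1)c1cc(OCc2ccccc2)c(OC)c(OCc2ccccc2)c1
F6 | step 9 | mixed trifluoroacetic anhydride of F5, (Z) | O=C(OC(=O)C(F)(F)F)/C=C(\Oc1cc(OCc2ccccc2)cc(OC)c1OCc1ccccc1)c1cc(OCc2ccccc2)c(OC)c(OCc2ccccc2)c1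
F7 | step 9 | 5,8-bis(benzyloxy)-2-[3,5-bis(benzyloxy)-4-methoxyphenyl]-7-methoxy-4H-chromen-4-one | COc1cc(OCc2ccccc2)c2c(=O)cc(-c3cc(OCc4ccccc4)c(OC)c(OCc4ccccc4)c3)oc2c1OCc1ccccc1
F8 | step 9 | 3,6-bis(benzyloxy)-1a-[3,5-bis(benzyloxy)-4-methoxyphenyl]-4-methoxy-1a,7a-dihydro-7H-oxireno[2,3-b]chromen-7-one (racemic, cis-fused 2,3-epoxide of F7) | O=C1[C@H]2O[C@@]2(c2cc(OCc3ccccc3)c(OC)c(OCc3ccccc3)c2)Oc2c1c(OCc1ccccc1)cc(OC)c2OCc1ccccc1
F9 | step 9 | 5,8-bis(benzyloxy)-2-[3,5-bis(benzyloxy)-4-methoxyphenyl]-3-hydroxy-7-methoxy-4H-chromen-4-one | COc1cc(OCc2ccccc2)c2c(=O)c(O)c(-c3cc(OCc4ccccc4)c(OC)c(OCc4ccccc4)c3)oc2c1OCc1ccccc1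
F10 | step 7 | methyl 2-diazo-3-[3,5-bis(benzyloxy)-4-methoxyphenyl]-3-oxopropanoate | COC(=O)C(=[N+]=[N-])C(=O)c1cc(OCc2ccccc2)c(OC)c(OCc2ccccc2)c1
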